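All runs come from a simulation for an exercise, noise included.

- 4 questions stood, a pair each for dusk and winter, and behind them one decision: whether the next flask was heated from 25 °C to 35 °C or left at 25 °C.

| setting | delta | theta | gamma | dusk | winter |
|---|---|---|---|---|---|
| substrate | 0.050 M | 0.050 M | 0.075 M | 0.050 M | 0.050 M |
| partner A | 1.3 equiv | 1.3 equiv | 1.3 equiv | 1.30 equiv | 1.30 equiv |
| partner B | 1.7 equiv | 3.8 equiv | 2.5 equiv | 2.50 equiv | 2.50 equiv |
| temperature | 10 °C | 30 °C | 10 °C | 25 °C | 35 °C |
| remark | run made earlier | run made earlier | run made earlier |  |  |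
| time |  |  |  | 25 h | 25 h |

| run | time / h | substrate / % | target / % | open intermediate / % | isomer of the product / % |
|---|---|---|---|---|---|
| delta | 6.00 | 96.6 | 1.3 | 2.8 | 0 |
| delta | 15.0 | 94.0 | 0.2 | 6.7 | 0.2 |
| delta | 30.0 | 88.7 | 0 | 11.0 | 0 |
| delta | 48.0 | 83.7 | 0.9 | 17.2 | 0.2 |
| theta | 6.00 | 75.3 | 0.4 | 23.5 | 0.9 |
| theta | 12.0 | 62.0 | 3.2 | 32.5 | 0.8 |
| theta | 20.0 | 53.2 | 6.2 | 36.5 | 3.1 |
| theta | 25.0 | 47.9 | 9.4 | 37.9 | 5.5 |
| gamma | 12.0 | 89.5 | 0.1 | 12.4 | 0 |
| gamma | 25.0 | 80.0 | 0.5 | 19.7 | 0.6 |
| gamma | 40.0 | 72.2 | 1.0 | 27.0 | 0.6 |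
| gamma | 48.0 | 68.8 | 1.4 | 28.6 | 0 |

(standard deviation of a reading: 0.5 percentage points)

1. which of these there is most of at the end, counted by the substrate in it, dusk (substrate / open intermediate / target / isomer of the product)
2. which of these there is most of at the end, counted by the substrate in it, winter (substrate / open intermediate / target / isomer of the product)
3. how much there is at the end of the one of these that leads, in percent of the substrate charged: dusk
4. how much there is at the end of the one of these that leads, in percent of the substrate charged: winter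

- candidate steps: partner B + partner A -> second intermediate; open intermediate + second intermediate -> target; target <-> isomer of the product; substrate + partner B -> open intermediate; partner B <-> dormant form

- I carried one number, the mean pull g: the logarithm of charged substrate over substrate left, divided by the time and by the charged c(partner B), which for theta at 25.0 h was 0.155 L mol⁻¹ h⁻¹. It is a pseudo-first-order constant per charged partner B, and it puts the mean of the bending c(partner B) curve in place of the curve.
- I checked what that replacement costs: theta's first reading, at 6.00 h, gave 0.249 L mol⁻¹ h⁻¹, so the mean over the longer time was 0.622 of it. I therefore compared g at equal times, and the asked time equals theta's last reading.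
- Gamma at 25.0 h and 10 °C, with charged c(partner B) of 0.188 M against theta's 0.190 M, gave 0.0476 L mol⁻¹ h⁻¹, so g rose 3.26-fold between the two temperatures.
- Dusk lay a quarter of that span below theta and winter a quarter above it, so one such step was a factor 1.34.
- My reckoning for dusk was g = 0.115 L mol⁻¹ h⁻¹, leaving substrate at 69.7 %. For winter it was g = 0.208 L mol⁻¹ h⁻¹, leaving 52.2 %, an extrapolation, since winter lay above the temperatures of the runs. Heating promised 18 percentage points, so I planned on winter.
- The forecast put substrate ahead in dusk at 71 % and substrate ahead in winter at 53 %, a point from mine in each, and its ground for winter was that “dormancy sets in faster and B is depleted relatively more”.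

The flasks gave substrate ahead in dusk at 68.3 % and substrate ahead in winter at 59.9 %.

    partner B + partner A → second intermediate (k = 1.43 × 10⁻⁴ L mol⁻¹ s⁻¹, Ea = 79.0 kJ mol⁻¹)
    open intermediate + second intermediate → target (k = 8.60 × 10⁻⁵ L mol⁻¹ s⁻¹, Ea = 57.0 kJ mol⁻¹)
    target ⇌ isomer of the product (K = 2.30, k = 1.07 × 10⁻⁵ s⁻¹, Ea = 98.0 kJ mol⁻¹, ΔH = −26.0 kJ mol⁻¹)
    substrate + partner B → open intermediate (k = 5.95 × 10⁻⁵ L mol⁻¹ s⁻¹, Ea = 61.0 kJ mol⁻¹)
    partner B ⇌ dormant form (K = 1.18, k = 5.54 × 10⁻⁶ s⁻¹, Ea = 93.0 kJ mol⁻¹, ΔH = 3.00 kJ mol⁻¹)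
    (constants at 25 °C)

Dusk gave g = 0.122 L mol⁻¹ h⁻¹ and winter 0.164 L mol⁻¹ h⁻¹, a rise of 1.34-fold where I had reckoned 1.80, so heating bought 8.4 points. In winter at 3.70 h, partner B went into second intermediate at 0.85 of its forward rate into dormant form, and the mid-point of turnover came at 2.55 h for dormant form against 5.65 h for open intermediate, with 17 % of partner B left at the end. The neighbour of winter charged with 10.0 equiv of partner B gave g = 0.236 L mol⁻¹ h⁻¹ and substrate 5.23 %.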